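**Retrosynthetic overview**
1. Target 16 ⇐ MOM removal ⇐ C8 ortho-formylation ⇐ C3' prenylation (lithiation between the two MOM ethers) ⇐ (3R)-isoflavan phenol 11; the alkene and the aldehyde enter only after all oxidising and reducing steps.
2. 11 ⇐ hydrogenolysis (C4–OH and 7-OBn) ⇐ cis-(3R,4R)-isoflavan-4-ol 9 ⇐ one Ru–H transfer-hydrogenation cascade on the flat isoflavone 7; C3 is set here by dynamic kinetic resolution, at the point where isoflavone reductase sets it.
3. Isoflavone 7 ⇐ oxidative 1,2-shift of ring B in chalcone 5 followed by base-induced O1–C2 closure (the isoflavone synthase logic).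
4. Chalcone 5 ⇐ Claisen–Schmidt condensation of acetophenone 4 (ring A) with aldehyde 2 (ring B).
5. Ring order: rings A and B are bought as aromatics; ring C is the only ring made (step 4) and no ring is formed after it.

Assumption: 1-(2,4-dihydroxy-6-methoxyphenyl)ethanone (3) is taken as a catalogue compound. Isoflavan numbering is used (O1, C2, C3, C4, ring A C5–C8, ring B primed).

**Step 1**
Reactants: 1 (2,4-dihydroxybenzaldehyde)
Product: 2 MOM-protected aldehyde 2,4-bis(methoxymethoxy)benzaldehyde
Conditions: MOMCl (3 equiv), i-Pr2NEt (4 equiv), DMAP (cat.), CH2Cl2, 0 → 40 °C, 16 h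
Reagents that add atoms: chloromethyl methyl ether (MOMCl), COCCl
Why: Williamson-type O-alkylation (MOM protection) of both phenols, with excess reagent forcing the hydrogen-bonded 2-OH, gives acetal ethers that survive the later basic, reductive and organolithium steps and later direct the lithiation of ring B.

**Step 2**
Reactants: 3 (1-(2,4-dihydroxy-6-methoxyphenyl)ethanone)
Product: 4 benzyl ether 1-[4-(benzyloxy)-2-hydroxy-6-methoxyphenyl]ethanone
Conditions: BnBr (1.05 equiv), K2CO3 (1.2 equiv), acetone, reflux, 6 h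
Reagents that add atoms: benzyl bromide, BrCc1ccccc1
Why: Selective Williamson etherification, because the 2-OH is locked in a hydrogen bond to the acetyl group and only the free 4-OH reacts; the benzyl group is chosen because step 6 removes it together with the C4 oxygen.

**Step 3**
Reactants: 4 (benzyl ether from step 2); 2 (aldehyde from step 1)
Product: 5 chalcone (E)-1-[4-(benzyloxy)-2-hydroxy-6-methoxyphenyl]-3-[2,4-bis(methoxymethoxy)phenyl]prop-2-en-1-one
Conditions: KOH (50% aq., 10 equiv), EtOH, 0 °C → rt, 48 h; AcOH to pH 6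
Reagents that add atoms: none
Why: Claisen–Schmidt aldol condensation, in which the acetophenone enolate adds to the non-enolisable aldehyde and E1cB loss of water gives the E-enone, the C6–C3–C6 chalcone from which the plant also starts.

**Step 4**
Reactants: 5 (chalcone)
Product: 7 isoflavone 7-(benzyloxy)-3-[2,4-bis(methoxymethoxy)phenyl]-5-methoxy-4H-chromen-4-one, via keto acetal 6 (not isolated)
Conditions: Tl(NO3)3·3H2O (1.2 equiv), MeOH/CH(OMe)3 3:1, rt, 4 h; filter; NaOMe (6 equiv), MeOH, 65 °C, 3 h
Reagents that add atoms: methanol, CO (its two OMe groups sit in 6 and leave again when ring C closes)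
Why: Oxidative 1,2-aryl shift (the Tl(NO3)3 chalcone-to-isoflavone rearrangement): oxythallation of the enone in methanol makes the electron-rich ring B migrate from C-beta to C-alpha to give acetal 6, and methoxide then causes E1cB loss of methanol and addition–elimination by the 2'-phenoxide, closing ring C without acid so the MOM ethers stay on.

**Step 5**
Reactants: 7 (isoflavone)
Product: 9 cis-isoflavan-4-ol (3R,4R)-7-(benzyloxy)-3-[2,4-bis(methoxymethoxy)phenyl]-5-methoxychroman-4-ol, via isoflavanone 8 (not isolated)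
Conditions: RuCl(p-cymene)[(R,R)-TsDPEN] (5 mol %), HCO2H (8 equiv), Et3N (12 equiv), EtOAc, 45 °C, 36 h
Reagents that add atoms: none
Why: Noyori–Ikariya asymmetric transfer hydrogenation with dynamic kinetic resolution: Ru–H first saturates C2=C3, isoflavanone 8 racemises fast at C3 through its enol in the amine-rich medium (which also protects the acid-labile carbinol and the MOM ethers), and the (R,R)-catalyst reduces only the enantiomer that gives the 4R carbinol with hydride delivered anti to the 3-aryl group, so C3 (R) and C4 (R, cis) are set together.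

**Step 6**
Reactants: 9 (cis-isoflavan-4-ol)
Product: 11 isoflavan phenol (3R)-3-[2,4-bis(methoxymethoxy)phenyl]-5-methoxychroman-7-ol, via diol 10 (not isolated)
Conditions: H2 (1 atm), 10% Pd/C, AcOH (2 equiv), EtOAc/EtOH 1:1, rt, 12 h
Reagents that add atoms: none
Why: Catalytic hydrogenolysis cleaves the benzyl ether first and then the C4–OH, a para-hydroxybenzylic alcohol flanked by two further ring oxygens (the reductive last stage of isoflavan biosynthesis), while C3 is not touched and keeps its R configuration.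

**Step 7**
Reactants: 11 (isoflavan phenol)
Product: 13 prenyl isoflavan (3R)-3-[2,4-bis(methoxymethoxy)-3-(3-methylbut-2-en-1-yl)phenyl]-5-methoxychroman-7-ol, via dilithio species 12 (not isolated)
Conditions: n-BuLi (2.3 equiv), THF, −20 → 0 °C, 1.5 h; CuI (10 mol %), prenyl bromide (1.4 equiv), −78 → −20 °C; H2O
Reagents that add atoms: 1-bromo-3-methylbut-2-ene (prenyl bromide), CC(C)=CCBr; n-butyllithium, [Li]CCCC (lithium only in 12)
Why: Directed ortho-metalation followed by copper-catalysed allylic substitution: the first equivalent of n-BuLi makes the 7-phenoxide, which protects ring A from deprotonation, the second removes the C3' proton between the two chelating MOM ethers, and the aryl anion attacks the primary carbon of prenyl bromide (SN2) to give the linear prenyl group.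

**Step 8**
Reactants: 13 (prenyl isoflavan)
Product: 15 aldehyde (3R)-7-hydroxy-3-[2,4-bis(methoxymethoxy)-3-(3-methylbut-2-en-1-yl)phenyl]-5-methoxychromane-8-carbaldehyde, via hydroxymethyl phenol 14 (not isolated)
Conditions: MgCl2 (3 equiv), Et3N (6 equiv), (CH2O)n (8 equiv), MeCN, 75 °C, 4 h; cold 1 M HCl work-up
Reagents that add atoms: formaldehyde (from paraformaldehyde), C=O
Why: Magnesium-mediated ortho-formylation (Casnati–Skattebøl): the magnesium phenoxide delivers formaldehyde only ortho to the single free OH, C8 is expected to be preferred over C6 because the 5-OMe group turns its methyl towards C6, and a second formaldehyde takes a hydride from intermediate 14 (Oppenauer-type) to give the aldehyde, with the prenyl group and MOM ethers inert.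

**Step 9**
Reactants: 15 (aldehyde)
Product: 16 target (3R)-3-[2,4-dihydroxy-3-(3-methylbut-2-en-1-yl)phenyl]-7-hydroxy-5-methoxychromane-8-carbaldehyde
Conditions: HCl (1.25 M in MeOH, 10 equiv), MeOH, rt → 35 °C, 6 h
Reagents that add atoms: none
Why: Acid-catalysed acetal exchange (MOM cleavage) in methanol frees the 2'- and 4'-phenols under conditions mild enough to leave the prenyl double bond, the hydrogen-bonded aldehyde, the 5-OMe group and the C3 stereocentre unchanged.

**Compound list**
1 | 2,4-dihydroxybenzaldehyde | O=Cc1ccc(O)cc1O | starting material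
2 | 2,4-bis(methoxymethoxy)benzaldehyde | COCOc1ccc(C=O)c(OCOC)c1 | intermediate
3 | 1-(2,4-dihydroxy-6-methoxyphenyl)ethanone | CC(=O)c1c(O)cc(O)cc1OC | starting material
4 | 1-[4-(benzyloxy)-2-hydroxy-6-methoxyphenyl]ethanone | CC(=O)c1c(O)cc(OCc2ccccc2)cc1OC | intermediate
5 | (E)-1-[4-(benzyloxy)-2-hydroxy-6-methoxyphenyl]-3-[2,4-bis(methoxymethoxy)phenyl]prop-2-en-1-one | COCOc1ccc(/C=C/C(=O)c2c(O)cc(OCc3ccccc3)cc2OC)c(OCOC)c1 | intermediate
6 | 1-[4-(benzyloxy)-2-hydroxy-6-methoxyphenyl]-2-[2,4-bis(methoxymethoxy)phenyl]-3,3-dimethoxypropan-1-one (racemic, not isolated) | COC(OC)C(C(=O)c1c(O)cc(OCc2ccccc2)cc1OC)c1ccc(OCOC)cc1OCOC | intermediate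
7 | 7-(benzyloxy)-3-[2,4-bis(methoxymethoxy)phenyl]-5-methoxy-4H-chromen-4-one | COCOc1ccc(C2=COc3cc(OCc4ccccc4)cc(OC)c3C2=O)c(OCOC)c1 | intermediate
8 | 7-(benzyloxy)-3-[2,4-bis(methoxymethoxy)phenyl]-5-methoxychroman-4-one (C3 racemising, not isolated) | COCOc1ccc(C2COc3cc(OCc4ccccc4)cc(OC)c3C2=O)c(OCOC)c1 | intermediate
9 | (3R,4R)-7-(benzyloxy)-3-[2,4-bis(methoxymethoxy)phenyl]-5-methoxychroman-4-ol (3-aryl and 4-OH cis) | COc1cc(OCc3ccccc3)cc2c1[C@H](O)[C@H](c1ccc(OCOC)cc1OCOC)CO2 | intermediate
10 | (3R,4R)-3-[2,4-bis(methoxymethoxy)phenyl]-5-methoxychromane-4,7-diol (not isolated) | COc1cc(O)cc2c1[C@H](O)[C@H](c1ccc(OCOC)cc1OCOC)CO2 | intermediate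
11 | (3R)-3-[2,4-bis(methoxymethoxy)phenyl]-5-methoxychroman-7-ol | COc1cc(O)cc2c1C[C@H](c1ccc(OCOC)cc1OCOC)CO2 | intermediate
12 | lithium (3R)-3-[3-lithio-2,4-bis(methoxymethoxy)phenyl]-5-methoxychroman-7-olate (not isolated) | COc1cc(O[Li])cc2c1C[C@H](c1ccc(OCOC)c([Li])c1OCOC)CO2 | intermediate
13 | (3R)-3-[2,4-bis(methoxymethoxy)-3-(3-methylbut-2-en-1-yl)phenyl]-5-methoxychroman-7-ol | COc1cc(O)cc2c1C[C@H](c1ccc(OCOC)c(CC=C(C)C)c1OCOC)CO2 | intermediate
14 | (3R)-8-(hydroxymethyl)-3-[2,4-bis(methoxymethoxy)-3-(3-methylbut-2-en-1-yl)phenyl]-5-methoxychroman-7-ol (in the flask as its magnesium salt, not isolated) | COc1cc(O)c(CO)c2c1C[C@H](c1ccc(OCOC)c(CC=C(C)C)c1OCOC)CO2 | intermediate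
15 | (3R)-7-hydroxy-3-[2,4-bis(methoxymethoxy)-3-(3-methylbut-2-en-1-yl)phenyl]-5-methoxychromane-8-carbaldehyde | COc1cc(O)c(C=O)c2c1C[C@H](c1ccc(OCOC)c(CC=C(C)C)c1OCOC)CO2 | intermediate
16 | (3R)-3-[2,4-dihydroxy-3-(3-methylbut-2-en-1-yl)phenyl]-7-hydroxy-5-methoxychromane-8-carbaldehyde | COc1cc(O)c(C=O)c2c1C[C@H](c1ccc(O)c(CC=C(C)C)c1O)CO2 | target

**Step count**
Total steps: 9. Longest linear sequence: 8 steps (3 → 4 → 5 → 7 → 9 → 11 → 13 → 15 → 16; the branch 1 → 2 joins at step 3 and is equally long).

**Steps most likely to fail, with fallbacks**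

Step 5 (Ru–H cascade). The C4 carbonyl sits next to the 5-OMe group and may react slowly or with poor dr/ee. The sense of induction is assigned by analogy with chromanone and tetralone reductions and must be confirmed on 9; the (S,S)-catalyst gives the antipode. The fallback sets out from 7 and sets C3 on an alkene instead. NaBH4 (THF/EtOH) reduces 7 to the racemic isoflavan-4-ol F1, which loses water with catalytic pyridinium p-toluenesulfonate (CH2Cl2, rt) to give the isoflav-3-ene F2. Asymmetric hydrogenation of F2 with [Ir(cod)((S)-tBu-PHOX)]BArF (or its enantiomer, whichever gives 3R; H2 50 bar, CH2Cl2) gives the (3R)-7-benzyloxyisoflavan F3; the benzyl ether survives the homogeneous iridium catalyst. Hydrogenolysis of F3 over 10% Pd/C comes back to the route at 11.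

Step 7 (prenylation of the dianion). The dilithio species may be poorly soluble, or the 7-phenoxide may be prenylated at oxygen or carbon. The fallback sets out from 11 and caps the phenol first. TIPSCl and imidazole (DMF) give the silyl ether F4, whose bulky, non-directing OTIPS group shields C6 and C8. n-BuLi (1.2 equiv, THF, 0 °C), then CuI and prenyl bromide, give the prenylated silyl ether F5, and Bu4NF (THF, 0 °C) comes back to the route at 13.

Step 8 (C8 against C6 formylation). The reaction may give a mixture of regioisomers or stop at the benzylic alcohol. The fallback sets out from 13 and brings the carbon in as a cyclic boronate, then oxidises separately. PhB(OH)2, (CH2O)n and catalytic propionic acid in refluxing toluene (Dean–Stark) give the 1,3,2-benzodioxaborin F6 at the less hindered C8. Exchange with propane-1,3-diol frees the hydroxymethyl phenol 14, now isolated, and MnO2 (CH2Cl2) oxidises it, so the fallback comes back to the route at 15.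

**Further compounds**
F1 | step 5 | 7-(benzyloxy)-3-[2,4-bis(methoxymethoxy)phenyl]-5-methoxychroman-4-ol (racemic, cis/trans mixture) | COc1cc(OCc3ccccc3)cc2c1C(O)C(c1ccc(OCOC)cc1OCOC)CO2
F2 | step 5 | 7-(benzyloxy)-3-[2,4-bis(methoxymethoxy)phenyl]-5-methoxy-2H-chromene | COc1cc(OCc3ccccc3)cc2c1C=C(c1ccc(OCOC)cc1OCOC)CO2
F3 | step 5 | (3R)-7-(benzyloxy)-3-[2,4-bis(methoxymethoxy)phenyl]-5-methoxychromane | COc1cc(OCc3ccccc3)cc2c1C[C@H](c1ccc(OCOC)cc1OCOC)CO2
F4 | step 7 | (3R)-3-[2,4-bis(methoxymethoxy)phenyl]-5-methoxy-7-[(triisopropylsilyl)oxy]chromane | COc1cc(O[Si](C(C)C)(C(C)C)C(C)C)cc2c1C[C@H](c1ccc(OCOC)cc1OCOC)CO2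
F5 | step 7 | (3R)-3-[2,4-bis(methoxymethoxy)-3-(3-methylbut-2-en-1-yl)phenyl]-5-methoxy-7-[(triisopropylsilyl)oxy]chromane | COc1cc(O[Si](C(C)C)(C(C)C)C(C)C)cc2c1C[C@H](c1ccc(OCOC)c(CC=C(C)C)c1OCOC)CO2
F6 | step 8 | 2-phenyl-4H-1,3,2-benzodioxaborin fused across O7 and the C8 methylene of 13 | COc1cc2c(c3c1C[C@H](c1ccc(OCOC)c(CC=C(C)C)c1OCOC)CO3)COB(c1ccccc1)O2
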